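Start from the vessel: a closed, stirred flask at constant volume and temperature, into which starting material, partner and precatalyst go together.

| setting | green | violet | spring | dawn |
|---|---|---|---|---|
| starting material | 0.068 M | 0.068 M | 0.068 M | 0.068 M |
| partner | 0.74 equiv | 1.7 equiv | 1.10 equiv | 1.10 equiv |
| precatalyst | 0.11 mol% | 0.11 mol% | 0.11 mol% | 0.11 mol% |
| remark | run made earlier | run made earlier |  |  |
| time |  |  | 8.0 min | 10 min |

| run | time / min | target / % | starting material / % | catalyst intermediate B / % | catalyst intermediate A / % |
|---|---|---|---|---|---|
| green | 0.667 | 0 | 99.3 | 0 | 2.0 |
| green | 1.00 | 0 | 101.0 | 1.4 | 0 |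
| green | 2.00 | 0 | 99.5 | 0 | 0 |
| green | 3.00 | 1.9 | 99.2 | 1.1 | 0.1 |
| green | 5.00 | 3.0 | 96.4 | 0 | 0 |
| green | 8.00 | 6.6 | 91.3 | 0 | 0.1 |
| violet | 0.667 | 0 | 99.9 | 0.6 | 0 |
| violet | 1.00 | 1.5 | 98.9 | 1.0 | 0 |
| violet | 2.00 | 1.4 | 97.4 | 0 | 0.4 |
| violet | 3.00 | 4.8 | 94.6 | 0.5 | 0 |
| violet | 5.00 | 8.8 | 90.2 | 0 | 0 |
| violet | 8.00 | 23.9 | 77.6 | 1.3 | 0.4 |

(scatter of a reading: 1 percentage point)

- which of these there is most of at the end, counted by the starting material in it, spring (catalyst intermediate A / starting material / catalyst intermediate B / target)
- which of these there is most of at the end, counted by the starting material in it, dawn (catalyst intermediate A / starting material / catalyst intermediate B / target)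
- amount of the one of these that there is most of at the end, in percent of the starting material charged, spring
- amount of the one of these that there is most of at the end, in percent of the starting material charged, dawn

Set the catalyst intermediates aside, for their readings reach no higher than 2.0% against a scatter of 1 percentage point, and follow the starting material. In the green run, target reads 3.0% at 5.00 min and gains 3.6 points in the 3.00 min after that, so the reaction gathers speed. Suppose the precatalyst releases working catalyst at a steady pace. Loss of starting material is then pseudo-first-order, with a rate constant growing in proportion to time. Integrate that rate, and the logarithm of c(starting material charged) over c(starting material) grows with the square of time. Call the clock time divided by the square root of that logarithm the induction time; under the square law it stays the same at every moment of a run. The last readings give 26.5 min for green and 15.9 min for violet.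

Doubt the square first, since each induction time rests on one reading. Run it backwards to 5.00 min: it gives 96.5% for green against 96.4% read, and 90.6% for violet against 90.2% read, both inside the scatter.

Next, bridge the two partner charges with a power: let the induction time fall as the partner charge rises, with the exponent 0.616. At 1.10 equiv this gives the induction time of the recipe, 20.8 min. Spring should then keep 86.2% of its starting material and dawn 79.3%.

Object once more: the induction time assumes the partner stays at its charge, yet in dawn, at one partner per starting material, 18.8% of it would be gone. So let dawn's figure lean upward. The ranking survives, as starting material stands above target by 59 points.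

The forecast says starting material at 87% for spring and starting material at 80% for dawn: “Starting material therefore remains dominant”.

Spring gives starting material at 86.9% and dawn starting material at 81.0%, which is 0.70 points and 1.7 points above the reckoning. In spring at 8.00 min, precatalyst still holds 77.5% of the catalyst charged. Put the induction time to work again at 4.00 min in spring: it gives 96.4%, and the flask holds 96.4%.

    catalyst intermediate A ⇌ catalyst intermediate B (K = 0.730, k = 530 s⁻¹)
    catalyst intermediate D → by-product + catalyst intermediate E (k = 66.0 s⁻¹)
    starting material + free catalyst → catalyst intermediate A (k = 130 L mol⁻¹ s⁻¹)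
    partner + catalyst intermediate B ⇌ catalyst intermediate C (K = 39.0 L mol⁻¹, k = 150 L mol⁻¹ s⁻¹)
    2 catalyst intermediate D → spent catalyst A (k = 5.90 L mol⁻¹ s⁻¹)
    partner + precatalyst → free catalyst + spent reagent (k = 0.00740 L mol⁻¹ s⁻¹)
    catalyst intermediate E → free catalyst + target (k = 10.0 s⁻¹)
    catalyst intermediate C → catalyst intermediate D (k = 150 s⁻¹)
    free catalyst + by-product → spent catalyst B (k = 0.140 L mol⁻¹ s⁻¹)

Now take a neighbour of spring with precatalyst cut to 0.028 mol%. Stretch the squared induction time of 20.8 min by the inverse of the loading, and 96.3% of the starting material should remain at 8.0 min. The computed neighbour holds 96.5%, with target at 3.53%.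

The earlier runs and the new flask stem from a simulated flask from invented constants, noise included.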